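The route rests on disconnecting the bond between carbon 5 of ring A and the prenyl CH2. An aromatic prenyltransferase forms this bond last by Friedel–Crafts alkylation of the unprotected (S)-ketol with dimethylallyl diphosphate, in one operation and without touching the labile α-hydroxy ketone. The step exploits that ring A carbon 5, ortho to the hydroxyl on carbon 4 and para to the hydroxyl on carbon 2, is the only free activated ring carbon because carbon 3 carries the methyl group. The precursor is the des-prenyl tetrahydroxy ketol, assembled by Weinreb ketone synthesis from O-benzyl-L-tyrosine, which supplies the stereocentre, and a lithiated dibenzyl ether of 2-methylresorcinol, then debenzylated by hydrogenolysis.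

Key step: step 7

Remark on numbering: ring A is the resorcinol ring, counted from the acyl-bearing carbon as carbon 1. Carbon 2 bears a hydroxyl, carbon 3 the methyl group, carbon 4 a hydroxyl, carbon 5 the prenyl group (hydrogen in the precursor) and carbon 6 a hydrogen. Ring B is the 4-hydroxyphenyl ring.

Remark on configuration: the carbinol carbon of the target is (S). Hydroxy-deamination of an L-α-amino acid with nitrous acid is assumed to run with net retention, so the L-tyrosine skeleton supplies this centre directly.

Remark on the ketone-forming step: the ketone is made by an organolithium/Weinreb amide union. Lewis-acid acylation of free 2-methylresorcinol with an α-acyloxy acid chloride is not used, because strong Lewis acids would expose the α-oxygenated centre to enolisation and acyl migration.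

Remark on materials: 2-methylresorcinol, O-benzyl-L-tyrosine and dimethylallyl diphosphate (the last as its triammonium salt) are commercial.

Step 1
Reactants: 1 2-methylresorcinol (2-methylbenzene-1,3-diol)
Product: 2 1,3-bis(benzyloxy)-2-methylbenzene
Conditions: BnBr (2.3 equiv), K2CO3, DMF, 60 °C
Reagents that add atoms: benzyl bromide, BrCc1ccccc1
Why: Williamson ether synthesis, in which both phenoxides of 1 are alkylated by the reactive benzylic halide under mild carbonate conditions to give ethers that tolerate organolithium chemistry and are later removed without acid or base.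

Step 2
Reactants: 2 1,3-bis(benzyloxy)-2-methylbenzene
Product: 3 1,3-bis(benzyloxy)-4-bromo-2-methylbenzene
Conditions: NBS (1.0 equiv), MeCN, 0 °C to rt, dark
Reagents that add atoms: N-bromosuccinimide, O=C1CCC(=O)N1Br
Why: Electrophilic aromatic bromination, which should go to ring position 4 because it is ortho to one benzyloxy group and para to the other (positions 4 and 6 are equivalent by symmetry, position 5 is meta to both), while one equivalent of NBS at low temperature in the dark should stop at the mono-bromide and leave the benzylic positions alone.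

Step 3
Reactants: 4 O-benzyl-L-tyrosine
Product: 5 (S)-3-[4-(benzyloxy)phenyl]-2-hydroxypropanoic acid
Conditions: NaNO2 (3 equiv), 1 M aq H2SO4/1,4-dioxane, 0 °C to rt
Reagents that add atoms: water, O
Why: Diazotisation–hydrolysis of an α-amino acid (hydroxy-deamination), in which the carboxylate displaces nitrogen from the diazonium ion to give an α-lactone that water opens, two inversions that amount to retention, so the (S)-centre of 4 becomes the (S)-carbinol of 5 while the benzyl ether keeps nitrous acid off the phenol ring.

Step 4
Reactants: 5 (S)-3-[4-(benzyloxy)phenyl]-2-hydroxypropanoic acid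
Product: 6 (S)-3-[4-(benzyloxy)phenyl]-2-hydroxy-N-methoxy-N-methylpropanamide
Conditions: MeNH(OMe)·HCl, EDC·HCl, HOBt, N-methylmorpholine, CH2Cl2, 0 °C to rt
Reagents that add atoms: N,O-dimethylhydroxylamine hydrochloride, CNOC.Cl
Why: Carbodiimide/HOBt amide coupling, in which the amine captures the active ester far faster than the secondary hydroxyl does and an α-hydroxy acid has no oxazolone pathway, so the Weinreb amide should form without erosion of the (S)-centre.

Step 5
Reactants: 6 (S)-3-[4-(benzyloxy)phenyl]-2-hydroxy-N-methoxy-N-methylpropanamide; 3 1,3-bis(benzyloxy)-4-bromo-2-methylbenzene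
Product: 10 (S)-1-[2,4-bis(benzyloxy)-3-methylphenyl]-3-[4-(benzyloxy)phenyl]-2-hydroxypropan-1-one, via chloromagnesium alkoxide 7 (not isolated), via aryllithium 8 (not isolated), via tetrahedral adduct 9 (not isolated)
Conditions: 3 (1.4 equiv), n-BuLi (1.4 equiv), THF, −78 °C; 6, i-PrMgCl (1.0 equiv), THF, −20 °C; combine at −78 °C, warm to 0 °C; aq NH4Cl
Reagents that add atoms: none
Why: Weinreb ketone synthesis after bromine–lithium exchange, in which the exchange outruns deprotonation at −78 °C, the pre-formed magnesium alkoxide removes the only acidic proton and shields the α-C–H from the base, and the chelated adduct 9 releases the ketone only on quench, so over-addition is excluded and the (S)-centre is carried through unchanged.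

Step 6
Reactants: 10 (S)-1-[2,4-bis(benzyloxy)-3-methylphenyl]-3-[4-(benzyloxy)phenyl]-2-hydroxypropan-1-one
Product: 11 (S)-1-(2,4-dihydroxy-3-methylphenyl)-2-hydroxy-3-(4-hydroxyphenyl)propan-1-one
Conditions: H2 (1 atm), 10% Pd/C, EtOAc/MeOH, rt
Reagents that add atoms: none
Why: Catalytic hydrogenolysis of three aryl benzyl ethers under neutral conditions that cannot enolise the α-hydroxy ketone, while the ortho-hydroxy aryl ketone, deactivated by conjugation and its internal hydrogen bond, should not be reduced at one atmosphere.

Step 7
Reactants: 11 (S)-1-(2,4-dihydroxy-3-methylphenyl)-2-hydroxy-3-(4-hydroxyphenyl)propan-1-one; 12 dimethylallyl diphosphate (used as its triammonium salt, 2 equiv)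
Product: 13 Lespeflorin C5, (S)-1-[2,4-dihydroxy-3-methyl-5-(3-methylbut-2-en-1-yl)phenyl]-2-hydroxy-3-(4-hydroxyphenyl)propan-1-one
Conditions: AtaPT (purified recombinant ABBA-fold aromatic prenyltransferase of Aspergillus terreus), Tris·HCl buffer pH 7.5, MgCl2 (5 mM), 5% v/v DMSO, 30 °C; EtOAc extraction, preparative HPLC
Reagents that add atoms: none
Why: The enzyme ionises 12 to a dimethylallyl cation–diphosphate ion pair held over the bound resorcinol ring of 11, carbon 5 of ring A attacks the primary carbon of the cation, and the arenium ion loses its proton to restore the arene, which is an enzymatic Friedel–Crafts alkylation (aromatic C-prenylation). The closest known reaction type is the C-prenylation of acylphloroglucinols, acylresorcinols, chalcones and dihydrochalcones by soluble ABBA-fold aromatic prenyltransferases, here applied to a new member of that substrate class. No ring is closed and no stereocentre is formed; the (S)-carbinol is a spectator that buffered water at pH 7.5 and 30 °C should neither enolise nor dehydrate, and the new ortho-prenyl phenol should not cyclise to a chroman as it would under acid. The step needs carbon over oxygen alkylation, ring A over ring B and linear over reverse attachment: within ring A the substrate leaves a single nucleophilic carbon, because carbon 5 is ortho to the hydroxyl on carbon 4 and para to the hydroxyl on carbon 2, carbon 3 is blocked by its methyl group and carbon 6 is meta to both hydroxyls. Ring A is further favoured over the ortho carbons of the ring B phenol because the hydroxyl on carbon 4, para to the carbonyl, is the most acidic phenol and is partly ionised at this pH, while the active site must supply the remaining discrimination and the linear mode of attachment, to be confirmed on analytical scale before the preparative run.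

Compound list

1 | 2-methylresorcinol (2-methylbenzene-1,3-diol) | Cc1c(O)cccc1O | starting material
2 | 1,3-bis(benzyloxy)-2-methylbenzene | Cc1c(OCc2ccccc2)cccc1OCc1ccccc1 | intermediate
3 | 1,3-bis(benzyloxy)-4-bromo-2-methylbenzene | Cc1c(OCc2ccccc2)ccc(Br)c1OCc1ccccc1 | intermediate
4 | O-benzyl-L-tyrosine | N[C@@H](Cc1ccc(OCc2ccccc2)cc1)C(=O)O | starting material
5 | (S)-3-[4-(benzyloxy)phenyl]-2-hydroxypropanoic acid | O[C@@H](Cc1ccc(OCc2ccccc2)cc1)C(=O)O | intermediate
6 | (S)-3-[4-(benzyloxy)phenyl]-2-hydroxy-N-methoxy-N-methylpropanamide | CON(C)C(=O)[C@@H](O)Cc1ccc(OCc2ccccc2)cc1 | intermediate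
7 | chloromagnesium alkoxide of 6 (formed in the flask) | CON(C)C(=O)[C@@H](O[Mg]Cl)Cc1ccc(OCc2ccccc2)cc1 | intermediate
8 | [2,4-bis(benzyloxy)-3-methylphenyl]lithium (formed in the flask) | [Li]c1ccc(OCc2ccccc2)c(C)c1OCc1ccccc1 | intermediate
9 | tetrahedral adduct of 7 and 8 (formed in the flask; O-lithio N-methoxy-N-methyl hemiaminal carrying the chloromagnesium alkoxide; hemiaminal carbon undefined, carbinol carbon as in 6) | CON(C)C(O[Li])(c1ccc(OCc2ccccc2)c(C)c1OCc1ccccc1)[C@@H](O[Mg]Cl)Cc1ccc(OCc2ccccc2)cc1 | intermediate
10 | (S)-1-[2,4-bis(benzyloxy)-3-methylphenyl]-3-[4-(benzyloxy)phenyl]-2-hydroxypropan-1-one | Cc1c(OCc2ccccc2)ccc(C(=O)[C@@H](O)Cc2ccc(OCc3ccccc3)cc2)c1OCc1ccccc1 | intermediate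
11 | (S)-1-(2,4-dihydroxy-3-methylphenyl)-2-hydroxy-3-(4-hydroxyphenyl)propan-1-one | Cc1c(O)ccc(C(=O)[C@@H](O)Cc2ccc(O)cc2)c1O | intermediate
12 | dimethylallyl diphosphate | CC(C)=CCOP(=O)(O)OP(=O)(O)O | starting material
13 | Lespeflorin C5 | CC(C)=CCc1cc(C(=O)[C@@H](O)Cc2ccc(O)cc2)c(O)c(C)c1O | target

Total step count: 7. Longest linear sequence: 5 steps (steps 3 to 7, from 4).

Steps most likely to fail

Step 7. The enzyme may not bind the C-methylated ketol productively. It may also deliver the dimethylallyl cation to the ortho carbons of the ring B phenol or to a phenoxide oxygen instead of carbon 5 of ring A. The fallback sets out from 1 and 6 and comes back at 13. It places the prenyl group on ring A chemically before the ketone is formed, and uses acid-labile methoxymethyl ethers because benzyl ethers could not be hydrogenolysed beside the prenyl alkene. Compound 1 is dibrominated (NBS, 2 equiv, MeCN, 0 °C) to 4,6-dibromo-2-methylbenzene-1,3-diol F1. F1 is protected (MOMCl, i-Pr2NEt, CH2Cl2) as 1,5-dibromo-2,4-bis(methoxymethoxy)-3-methylbenzene F2. A single bromine–lithium exchange (n-BuLi, 1.0 equiv, THF, −78 °C) should give [5-bromo-2,4-bis(methoxymethoxy)-3-methylphenyl]lithium F3. Transmetallation of F3 with CuBr·SMe2 should give [5-bromo-2,4-bis(methoxymethoxy)-3-methylphenyl]copper F4. F4 is alkylated with prenyl bromide (1-bromo-3-methylbut-2-ene) to 1-bromo-2,4-bis(methoxymethoxy)-3-methyl-5-(3-methylbut-2-en-1-yl)benzene F5. Separately, 6 is debenzylated (H2, 10% Pd/C, EtOAc) to (S)-2-hydroxy-3-(4-hydroxyphenyl)-N-methoxy-N-methylpropanamide F6. Its phenol alone is then etherified (MOMCl, K2CO3, acetone) to (S)-2-hydroxy-N-methoxy-3-[4-(methoxymethoxy)phenyl]-N-methylpropanamide F7. F5 is lithiated (n-BuLi, THF, −78 °C) to [2,4-bis(methoxymethoxy)-3-methyl-5-(3-methylbut-2-en-1-yl)phenyl]lithium F8. F8 is combined, as in step 5, with the chloromagnesium alkoxide F9 made from F7 and i-PrMgCl. The tetrahedral adduct F10 should give on NH4Cl work-up (S)-1-[2,4-bis(methoxymethoxy)-3-methyl-5-(3-methylbut-2-en-1-yl)phenyl]-2-hydroxy-3-[4-(methoxymethoxy)phenyl]propan-1-one F11. The three phenolic methoxymethyl ethers of F11 are cleaved with dilute HCl in MeOH at room temperature, mild enough to leave the prenyl group uncyclised, to give 13.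

Step 5. Addition to the magnesium alkoxide may stall, so that the aryllithium is protonated or decomposes on warming before it reaches the amide carbonyl. The fallback sets out from 6 and comes back at 11, with the hydroxyl masked covalently. Compound 6 is O-benzylated under acid catalysis (benzyl 2,2,2-trichloroacetimidate, catalytic TfOH, CH2Cl2/cyclohexane, rt), with no base that could touch the stereocentre, to (S)-2-(benzyloxy)-3-[4-(benzyloxy)phenyl]-N-methoxy-N-methylpropanamide F12. F12 is added to aryllithium 8, made from 3 and n-BuLi as before, at −78 °C in an ordinary Weinreb ketone synthesis. The tetrahedral lithium adduct F13 should collapse on NH4Cl work-up to (S)-2-(benzyloxy)-1-[2,4-bis(benzyloxy)-3-methylphenyl]-3-[4-(benzyloxy)phenyl]propan-1-one F14. Hydrogenolysis of F14 under the conditions of step 6 removes all four benzyl groups and returns the route at 11.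

Step 6. The aryl ketone may be over-reduced, or the α-hydroxyl lost reductively, while the last benzyl ether is still being cleaved. The fallback sets out from 10 and comes back at 11 by a non-reductive, Lewis-acid debenzylation. Compound 10 is treated with BCl3 in the presence of pentamethylbenzene as benzyl-cation scavenger (CH2Cl2, −78 °C, then MeOH quench). This cleaves aryl benzyl ethers without hydrogen or palladium and gives 11 directly; no new isolated compound is involved.

Further compounds

F1 | step 7 | 4,6-dibromo-2-methylbenzene-1,3-diol | Cc1c(O)c(Br)cc(Br)c1O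
F2 | step 7 | 1,5-dibromo-2,4-bis(methoxymethoxy)-3-methylbenzene | COCOc1c(Br)cc(Br)c(OCOC)c1C
F3 | step 7 | [5-bromo-2,4-bis(methoxymethoxy)-3-methylphenyl]lithium | [Li]c1cc(Br)c(OCOC)c(C)c1OCOC
F4 | step 7 | [5-bromo-2,4-bis(methoxymethoxy)-3-methylphenyl]copper | [Cu]c1cc(Br)c(OCOC)c(C)c1OCOC
F5 | step 7 | 1-bromo-2,4-bis(methoxymethoxy)-3-methyl-5-(3-methylbut-2-en-1-yl)benzene | Brc1cc(CC=C(C)C)c(OCOC)c(C)c1OCOC
F6 | step 7 | (S)-2-hydroxy-3-(4-hydroxyphenyl)-N-methoxy-N-methylpropanamide | CON(C)C(=O)[C@@H](O)Cc1ccc(O)cc1
F7 | step 7 | (S)-2-hydroxy-N-methoxy-3-[4-(methoxymethoxy)phenyl]-N-methylpropanamide | CON(C)C(=O)[C@@H](O)Cc1ccc(OCOC)cc1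
F8 | step 7 | [2,4-bis(methoxymethoxy)-3-methyl-5-(3-methylbut-2-en-1-yl)phenyl]lithium | [Li]c1cc(CC=C(C)C)c(OCOC)c(C)c1OCOC
F9 | step 7 | chloromagnesium alkoxide of F7 | CON(C)C(=O)[C@@H](O[Mg]Cl)Cc1ccc(OCOC)cc1
F10 | step 7 | tetrahedral adduct of F8 and F9 | CON(C)C(O[Li])(c1cc(CC=C(C)C)c(OCOC)c(C)c1OCOC)[C@@H](O[Mg]Cl)Cc1ccc(OCOC)cc1
F11 | step 7 | (S)-1-[2,4-bis(methoxymethoxy)-3-methyl-5-(3-methylbut-2-en-1-yl)phenyl]-2-hydroxy-3-[4-(methoxymethoxy)phenyl]propan-1-one | COCOc1c(C)c(OCOC)c(CC=C(C)C)cc1C(=O)[C@@H](O)Cc1ccc(OCOC)cc1
F12 | step 5 | (S)-2-(benzyloxy)-3-[4-(benzyloxy)phenyl]-N-methoxy-N-methylpropanamide | CON(C)C(=O)[C@@H](OCc1ccccc1)Cc1ccc(OCc2ccccc2)cc1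
F13 | step 5 | tetrahedral lithium adduct of F12 and 8 | CON(C)C(O[Li])(c1ccc(OCc2ccccc2)c(C)c1OCc1ccccc1)[C@@H](OCc1ccccc1)Cc1ccc(OCc2ccccc2)cc1
F14 | step 5 | (S)-2-(benzyloxy)-1-[2,4-bis(benzyloxy)-3-methylphenyl]-3-[4-(benzyloxy)phenyl]propan-1-one | Cc1c(OCc2ccccc2)ccc(C(=O)[C@@H](OCc2ccccc2)Cc2ccc(OCc3ccccc3)cc2)c1OCc1ccccc1
F0 | step 6 | none | none
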